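The route rests on cutting the bond between C1 of the central 3,5-dimethoxy-4-aryloxyphenyl ring (ring B) and C2 of the dihydrobenzofuran. C2 carries the ring oxygen O1, so it is a natural α-oxy radical centre; it is introduced as a carboxylate, tied to the C3 hydroxymethyl group as a cis-fused γ-lactone (a temporary ring). Saponification of this lactone and decarboxylative arylation under NiCl2·glyme/dtbbpy and Ir[dF(CF3)ppy]2(dtbbpy)PF6 photocatalysis with the complete erythro arylglycerol aryl bromide should forge the aryl–C2 bond and the 2,3-trans stereocentre in one operation, the C3 centre steering the aryl group. Both partners carry free hydroxyls; one phenolic silyl ether is removed last.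

Key step: step 12

Assumption: the MgCl2-catalysed anti-aldol of the aryloxyacetyl imide (step 4) is taken to follow the chelated Z-enolate sense of induction known for N-propionyloxazolidinones (aldehyde anti to benzyl); if the aryloxy group reversed the facial sense, the (S)-auxiliary would be used instead.

Step 1
Reactants: 1 (R)-4-benzyloxazolidin-2-one; 2 bromoacetyl bromide
Product: 3 (R)-4-benzyl-3-(2-bromoacetyl)oxazolidin-2-one
Conditions: n-BuLi, THF, −78 °C; then 2, −78 to 0 °C
Reagents that add atoms: none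
Why: N-acylation of the lithiated oxazolidinone, in which the acyl bromide should react far faster than the alkyl bromide at low temperature.

Step 2
Reactants: 3 (R)-4-benzyl-3-(2-bromoacetyl)oxazolidin-2-one; 4 4-bromo-2,6-dimethoxyphenol
Product: 5 (R)-4-benzyl-3-[2-(4-bromo-2,6-dimethoxyphenoxy)acetyl]oxazolidin-2-one
Conditions: K2CO3, MeCN, rt
Reagents that add atoms: none
Why: Williamson ether synthesis in which the hindered but nucleophilic 2,6-dimethoxyphenoxide displaces the activated α-bromide while the mild carbonate base leaves the imide intact.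

Step 3
Reactants: 6 vanillin
Product: 7 3-methoxy-4-(triisopropylsilyloxy)benzaldehyde
Conditions: TIPSCl, imidazole, DMF, rt
Reagents that add atoms: triisopropylsilyl chloride CC(C)[Si](Cl)(C(C)C)C(C)C
Why: Standard phenol silylation, the triisopropylsilyl aryl ether being chosen because it should survive amine base, Lewis acid, borohydride and carboxylate in the later steps.

Step 4
Reactants: 5 (R)-4-benzyl-3-[2-(4-bromo-2,6-dimethoxyphenoxy)acetyl]oxazolidin-2-one; 7 3-methoxy-4-(triisopropylsilyloxy)benzaldehyde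
Product: 9 (R)-4-benzyl-3-[(2S,3S)-2-(4-bromo-2,6-dimethoxyphenoxy)-3-hydroxy-3-[3-methoxy-4-(triisopropylsilyloxy)phenyl]propanoyl]oxazolidin-2-one, via O-trimethylsilyl aldol adduct 8 (not isolated)
Conditions: MgCl2 (20 mol%), Et3N, TMSCl, EtOAc, rt; then THF/1 M HCl 5:1, rt
Reagents that add atoms: none
Why: MgCl2-catalysed direct anti-aldol reaction of an N-acyloxazolidinone (Evans-type anti-aldol), in which the chelated magnesium Z-enolate should add to the aldehyde on the face opposite the benzyl group through a boat transition state, so the auxiliary sets both carbinol centres (2S,3S, the erythro pair), O-silylation turns the magnesium over, and mild acid removes the trimethylsilyl ether.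

Step 5
Reactants: 9 (R)-4-benzyl-3-[(2S,3S)-2-(4-bromo-2,6-dimethoxyphenoxy)-3-hydroxy-3-[3-methoxy-4-(triisopropylsilyloxy)phenyl]propanoyl]oxazolidin-2-one
Product: 10 (1S,2R)-2-(4-bromo-2,6-dimethoxyphenoxy)-1-[3-methoxy-4-(triisopropylsilyloxy)phenyl]propane-1,3-diol
Conditions: NaBH4, THF/H2O 4:1, 0 °C to rt
Reagents that add atoms: none
Why: Reductive cleavage of the auxiliary by borohydride attack on the exocyclic imide carbonyl should give the primary alcohol without touching the aryl bromide, the silyl ether or either stereocentre.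

Step 6
Reactants: 11 5-bromovanillin
Product: 12 2-bromo-4-(1,3-dioxolan-2-yl)-6-methoxyphenol
Conditions: ethylene glycol, p-TsOH·H2O (cat.), toluene, reflux, Dean–Stark; Et3N quench
Reagents that add atoms: ethylene glycol OCCO
Why: Acid-catalysed acetalisation driven by azeotropic removal of water masks the aldehyde against the organometallic and enolate steps that follow.

Step 7
Reactants: 12 2-bromo-4-(1,3-dioxolan-2-yl)-6-methoxyphenol
Product: 13 2-[3-bromo-5-methoxy-4-(methoxymethoxy)phenyl]-1,3-dioxolane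
Conditions: MOMCl, i-Pr2NEt, CH2Cl2, 0 °C to rt
Reagents that add atoms: chloromethyl methyl ether COCCl
Why: Base-mediated methoxymethyl etherification of the phenol, which the acetal tolerates and which one later acid treatment removes together with the acetal.

Step 8
Reactants: 13 2-[3-bromo-5-methoxy-4-(methoxymethoxy)phenyl]-1,3-dioxolane
Product: 14 2-[5-(1,3-dioxolan-2-yl)-3-methoxy-2-(methoxymethoxy)phenyl]-4,4,5,5-tetramethyl-1,3,2-dioxaborolane
Conditions: B2pin2, Pd(dppf)Cl2 (3 mol%), KOAc, 1,4-dioxane, 90 °C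
Reagents that add atoms: bis(pinacolato)diboron CC1(C)OB(OC1(C)C)B1OC(C)(C)C(C)(C)O1
Why: Miyaura borylation of an aryl bromide, under which acetal and methoxymethyl ether are inert.

Step 9
Reactants: 14 2-[5-(1,3-dioxolan-2-yl)-3-methoxy-2-(methoxymethoxy)phenyl]-4,4,5,5-tetramethyl-1,3,2-dioxaborolane; 15 furan-2(5H)-one
Product: 16 (S)-4-[5-(1,3-dioxolan-2-yl)-3-methoxy-2-(methoxymethoxy)phenyl]dihydrofuran-2(3H)-one
Conditions: [Rh(OH)(cod)]2 (2.5 mol%), (S)-BINAP (6 mol%), KOH (0.2 equiv), 1,4-dioxane/H2O 10:1, 50 °C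
Reagents that add atoms: none
Why: Hayashi–Miyaura asymmetric 1,4-addition of the arylboronate to the butenolide, in which (S)-BINAP is expected, by analogy with cyclic enones, to deliver the aryl group to the face that gives the 4S lactone (the future C3 of the dihydrobenzofuran), while the lactone already holds the future hydroxymethyl and carboxyl carbons.

Step 10
Reactants: 16 (S)-4-[5-(1,3-dioxolan-2-yl)-3-methoxy-2-(methoxymethoxy)phenyl]dihydrofuran-2(3H)-one
Product: 17 (3R,4S)-3-bromo-4-[5-(1,3-dioxolan-2-yl)-3-methoxy-2-(methoxymethoxy)phenyl]dihydrofuran-2(3H)-one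
Conditions: LiHMDS, THF, −78 °C; then NBS, −78 °C; sat. aq. NH4Cl
Reagents that add atoms: N-bromosuccinimide O=C1CCC(=O)N1Br
Why: Electrophilic α-bromination of the lactone lithium enolate, in which bromine should enter anti to the adjacent aryl group to give the trans bromide needed for backside displacement (any cis epimer can equilibrate through the enolate in step 11).

Step 11
Reactants: 17 (3R,4S)-3-bromo-4-[5-(1,3-dioxolan-2-yl)-3-methoxy-2-(methoxymethoxy)phenyl]dihydrofuran-2(3H)-one
Product: 19 cis-fused γ-lactone of (2S,3S)-5-formyl-3-(hydroxymethyl)-7-methoxy-2,3-dihydrobenzofuran-2-carboxylic acid, via phenol aldehyde bromolactone 18 (not isolated)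
Conditions: 3 M aq. HCl, THF, 50 °C; then K2CO3 to pH 10, rt; then 1 M HCl to pH 2
Reagents that add atoms: water O
Why: Acid hydrolysis removes the methoxymethyl ether and the dioxolane, and the liberated phenoxide then closes the dihydrobenzofuran by intramolecular Williamson displacement (5-exo-tet, inversion at the brominated carbon), which can only give the cis-fused tricycle; final acidification relactonises any ring-opened hydroxy acid.

Step 12
Reactants: 19 cis-fused γ-lactone of (2S,3S)-5-formyl-3-(hydroxymethyl)-7-methoxy-2,3-dihydrobenzofuran-2-carboxylic acid; 10 (1S,2R)-2-(4-bromo-2,6-dimethoxyphenoxy)-1-[3-methoxy-4-(triisopropylsilyloxy)phenyl]propane-1,3-diol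
Product: 21 (2R,3S)-2-{4-[(1S,2R)-1,3-dihydroxy-1-[3-methoxy-4-(triisopropylsilyloxy)phenyl]propan-2-yl]oxy-3,5-dimethoxyphenyl}-3-(hydroxymethyl)-7-methoxy-2,3-dihydrobenzofuran-5-carbaldehyde, via caesium hydroxy carboxylate 20 (not isolated)
Conditions: 19 (1.5 equiv), CsOH·H2O (1.0 equiv to 19), THF/H2O, rt, evaporate; then 10, Ir[dF(CF3)ppy]2(dtbbpy)PF6 (2 mol%), NiCl2·glyme (10 mol%), dtbbpy (15 mol%), degassed DMF, blue LEDs (450 nm), rt
Reagents that add atoms: none
Why: Hydroxide opens lactone 19 to carboxylate 20, the photoexcited trivalent iridium complex oxidises the carboxylate, loss of CO2 gives the C2 radical stabilised by ring oxygen O1, zerovalent nickel inserts into the C–Br bond of 10, and radical capture by the divalent aryl-nickel bromide followed by reductive elimination from trivalent nickel forms the C(aryl)–C2 bond before divalent iridium returns nickel to the zerovalent state. The closest known reaction type is the metallaphotoredox decarboxylative arylation of α-oxy carboxylic acids such as tetrahydrofuran-2-carboxylic acid with aryl bromides. No ring is closed in this step; the lactone opened just before served only to deliver carboxyl and hydroxymethyl together. The new stereocentre C2 is controlled by the existing C3 centre: the radical is planar, so the original C2 configuration is irrelevant, and the aryl-nickel unit should bond on the face anti to the C3 hydroxymethyl group to give the 2,3-trans (2R,3S) ring. The step needs trans diastereoselectivity and cross-coupling in preference to β-hydride elimination to the benzofuran or protodecarboxylation; the first is secured by the C3 substituent, the second by fast reductive elimination at an aryl bromide without ortho substituents, and chemoselectivity by the carboxylate being the only readily oxidised group once the phenol is silylated, free alcohols and the aldehyde being inert to both catalysts.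

Step 13
Reactants: 21 (2R,3S)-2-{4-[(1S,2R)-1,3-dihydroxy-1-[3-methoxy-4-(triisopropylsilyloxy)phenyl]propan-2-yl]oxy-3,5-dimethoxyphenyl}-3-(hydroxymethyl)-7-methoxy-2,3-dihydrobenzofuran-5-carbaldehyde
Product: 22 CID53356209, (2R,3S)-2-{4-[(1S,2R)-1,3-dihydroxy-1-(4-hydroxy-3-methoxyphenyl)propan-2-yl]oxy-3,5-dimethoxyphenyl}-3-(hydroxymethyl)-7-methoxy-2,3-dihydrobenzofuran-5-carbaldehyde
Conditions: TBAF, AcOH (1:1), THF, 0 °C
Reagents that add atoms: none
Why: Fluoride cleavage of the aryl silyl ether under acetic acid buffering should free the phenol without base-induced quinone methide formation at the para benzylic alcohol and without touching the aldehyde.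

Compound list
1 | (R)-4-benzyloxazolidin-2-one | O=C1N[C@H](Cc2ccccc2)CO1 | starting material
2 | bromoacetyl bromide | O=C(Br)CBr | starting material
3 | (R)-4-benzyl-3-(2-bromoacetyl)oxazolidin-2-one | O=C(CBr)N1[C@H](Cc2ccccc2)COC1=O | intermediate
4 | 4-bromo-2,6-dimethoxyphenol | COc1cc(Br)cc(OC)c1O | starting material
5 | (R)-4-benzyl-3-[2-(4-bromo-2,6-dimethoxyphenoxy)acetyl]oxazolidin-2-one | O=C(COc1c(OC)cc(Br)cc1OC)N1[C@H](Cc2ccccc2)COC1=O | intermediate
6 | vanillin (4-hydroxy-3-methoxybenzaldehyde) | COc1cc(C=O)ccc1O | starting material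
7 | 3-methoxy-4-(triisopropylsilyloxy)benzaldehyde | COc1cc(C=O)ccc1O[Si](C(C)C)(C(C)C)C(C)C | intermediate
8 | (R)-4-benzyl-3-[(2S,3S)-2-(4-bromo-2,6-dimethoxyphenoxy)-3-[3-methoxy-4-(triisopropylsilyloxy)phenyl]-3-(trimethylsilyloxy)propanoyl]oxazolidin-2-one (not isolated) | COc1cc([C@H](O[Si](C)(C)C)[C@@H](C(=O)N2[C@H](Cc3ccccc3)COC2=O)Oc4c(OC)cc(Br)cc4OC)ccc1O[Si](C(C)C)(C(C)C)C(C)C | intermediate
9 | (R)-4-benzyl-3-[(2S,3S)-2-(4-bromo-2,6-dimethoxyphenoxy)-3-hydroxy-3-[3-methoxy-4-(triisopropylsilyloxy)phenyl]propanoyl]oxazolidin-2-one | COc1cc([C@H](O)[C@@H](C(=O)N2[C@H](Cc3ccccc3)COC2=O)Oc4c(OC)cc(Br)cc4OC)ccc1O[Si](C(C)C)(C(C)C)C(C)C | intermediate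
10 | (1S,2R)-2-(4-bromo-2,6-dimethoxyphenoxy)-1-[3-methoxy-4-(triisopropylsilyloxy)phenyl]propane-1,3-diol (erythro) | COc1cc([C@H](O)[C@@H](CO)Oc2c(OC)cc(Br)cc2OC)ccc1O[Si](C(C)C)(C(C)C)C(C)C | intermediate
11 | 5-bromovanillin (3-bromo-4-hydroxy-5-methoxybenzaldehyde) | COc1cc(C=O)cc(Br)c1O | starting material
12 | 2-bromo-4-(1,3-dioxolan-2-yl)-6-methoxyphenol | COc1cc(C2OCCO2)cc(Br)c1O | intermediate
13 | 2-[3-bromo-5-methoxy-4-(methoxymethoxy)phenyl]-1,3-dioxolane | COCOc1c(Br)cc(C2OCCO2)cc1OC | intermediate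
14 | 2-[5-(1,3-dioxolan-2-yl)-3-methoxy-2-(methoxymethoxy)phenyl]-4,4,5,5-tetramethyl-1,3,2-dioxaborolane | COCOc1c(B2OC(C)(C)C(C)(C)O2)cc(C3OCCO3)cc1OC | intermediate
15 | furan-2(5H)-one | O=C1OCC=C1 | starting material
16 | (S)-4-[5-(1,3-dioxolan-2-yl)-3-methoxy-2-(methoxymethoxy)phenyl]dihydrofuran-2(3H)-one | O=C1C[C@@H](c2cc(C3OCCO3)cc(OC)c2OCOC)CO1 | intermediate
17 | (3R,4S)-3-bromo-4-[5-(1,3-dioxolan-2-yl)-3-methoxy-2-(methoxymethoxy)phenyl]dihydrofuran-2(3H)-one (Br trans to aryl) | O=C1[C@H](Br)[C@@H](c2cc(C3OCCO3)cc(OC)c2OCOC)CO1 | intermediate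
18 | (3R,4S)-3-bromo-4-(5-formyl-2-hydroxy-3-methoxyphenyl)dihydrofuran-2(3H)-one (not isolated) | O=C1[C@H](Br)[C@@H](c2cc(C=O)cc(OC)c2O)CO1 | intermediate
19 | cis-fused γ-lactone of (2S,3S)-5-formyl-3-(hydroxymethyl)-7-methoxy-2,3-dihydrobenzofuran-2-carboxylic acid (carboxyl carbon on C2 joined through oxygen to the CH2 on C3) | O=C1OC[C@@H]2c3cc(C=O)cc(OC)c3O[C@H]12 | intermediate
20 | caesium (2S,3S)-5-formyl-3-(hydroxymethyl)-7-methoxy-2,3-dihydrobenzofuran-2-carboxylate (not isolated) | [Cs+].[O-]C(=O)[C@H]1Oc2c(OC)cc(C=O)cc2[C@H]1CO | intermediate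
21 | (2R,3S)-2-{4-[(1S,2R)-1,3-dihydroxy-1-[3-methoxy-4-(triisopropylsilyloxy)phenyl]propan-2-yl]oxy-3,5-dimethoxyphenyl}-3-(hydroxymethyl)-7-methoxy-2,3-dihydrobenzofuran-5-carbaldehyde | COc1cc([C@H](O)[C@@H](CO)Oc2c(OC)cc([C@@H]3Oc4c(OC)cc(C=O)cc4[C@H]3CO)cc2OC)ccc1O[Si](C(C)C)(C(C)C)C(C)C | intermediate
22 | CID53356209, (2R,3S)-2-{4-[(1S,2R)-1,3-dihydroxy-1-(4-hydroxy-3-methoxyphenyl)propan-2-yl]oxy-3,5-dimethoxyphenyl}-3-(hydroxymethyl)-7-methoxy-2,3-dihydrobenzofuran-5-carbaldehyde | COc1cc([C@H](O)[C@@H](CO)Oc2c(OC)cc([C@@H]3Oc4c(OC)cc(C=O)cc4[C@H]3CO)cc2OC)ccc1O | target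

Total step count: 13. Longest linear sequence: 8 steps (steps 6 to 13, from 5-bromovanillin 11).

Steps most likely to fail

Step 12. The C2 radical may be lost before productive coupling, by β-hydride elimination at nickel towards the aromatic benzofuran or by hydrogen-atom capture (protodecarboxylation), and facial control at C2 may be incomplete. The fallback sets out from 19 and 10 and comes back to the route at 22; it replaces the photochemical radical generation by a thermal nickel cycle with a preformed arylzinc and a redox-active ester.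
- Lactone 19 is saponified (LiOH, THF/H2O) and silylated (TBSCl, imidazole, DMF; K2CO3, MeOH/H2O work-up to cleave the silyl ester) to give (2S,3S)-3-[(tert-butyldimethylsilyloxy)methyl]-5-formyl-7-methoxy-2,3-dihydrobenzofuran-2-carboxylic acid F1.
- F1 is esterified with N-hydroxyphthalimide (DIC, DMAP cat., CH2Cl2) to the N-hydroxyphthalimide ester F2.
- Diol 10 is silylated (TBSOTf, 2,6-lutidine, CH2Cl2) to the bis(tert-butyldimethylsilyl) ether F3, which is metalated (n-BuLi, THF, −78 °C; then ZnCl2) to the arylzinc chloride F4.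
- Decarboxylative Negishi-type coupling of F2 with F4 (NiCl2·glyme 20 mol%, dtbbpy 40 mol%, THF/DMF, rt) should give the fully silylated trans coupling product F5.
- Global desilylation (TBAF/AcOH, THF) should give 22.

Step 4. The aryloxy oxygen may perturb magnesium chelation, so that facial selectivity is poor or reversed, and the aldol equilibrium may lie on the side of the starting materials for the electron-rich aldehyde. The fallback sets out from 4 and 7 and comes back at 10; it uses the boron-mediated Evans syn aldol, which fixes the aryloxy-bearing centre, followed by Mitsunobu inversion of the carbinol.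
- Phenol 4 is alkylated with commercial (S)-4-benzyl-3-(chloroacetyl)oxazolidin-2-one (K2CO3, NaI, MeCN) to (S)-4-benzyl-3-[2-(4-bromo-2,6-dimethoxyphenoxy)acetyl]oxazolidin-2-one F6.
- Bu2BOTf, i-Pr2NEt, CH2Cl2, −78 to 0 °C, then 7, should give the syn adduct (S)-4-benzyl-3-[(2S,3R)-2-(4-bromo-2,6-dimethoxyphenoxy)-3-hydroxy-3-[3-methoxy-4-(triisopropylsilyloxy)phenyl]propanoyl]oxazolidin-2-one F7.
- NaBH4 in THF/H2O gives the threo diol (1R,2R)-2-(4-bromo-2,6-dimethoxyphenoxy)-1-[3-methoxy-4-(triisopropylsilyloxy)phenyl]propane-1,3-diol F8.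
- Selective primary acetylation (AcCl, 2,4,6-collidine, CH2Cl2, −78 °C) gives (2R,3R)-2-(4-bromo-2,6-dimethoxyphenoxy)-3-hydroxy-3-[3-methoxy-4-(triisopropylsilyloxy)phenyl]propyl acetate F9.
- Mitsunobu inversion (4-nitrobenzoic acid, PPh3, DIAD, THF, 0 °C) gives (1S,2R)-3-acetoxy-2-(4-bromo-2,6-dimethoxyphenoxy)-1-[3-methoxy-4-(triisopropylsilyloxy)phenyl]propyl 4-nitrobenzoate F10.
- Methanolysis of both esters (K2CO3, MeOH, 0 °C) returns 10.

Step 9. Protodeboronation of the ortho-alkoxy arylboronate may outrun conjugate addition to the weakly reactive butenolide, and enantioselectivity may erode. The fallback sets out from 14 and comes back at 16; it separates C–C bond formation from the creation of the stereocentre.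
- Suzuki–Miyaura coupling of 14 with commercial 4-bromofuran-2(5H)-one (Pd(PPh3)4, aq. K2CO3, THF, 60 °C) gives 4-[5-(1,3-dioxolan-2-yl)-3-methoxy-2-(methoxymethoxy)phenyl]furan-2(5H)-one F11.
- Enantioselective conjugate reduction with copper hydride generated from Cu(OAc)2, p-tol-BINAP (the antipode that gives the S lactone) and polymethylhydrosiloxane with t-BuOH in toluene should give 16.

Further compounds
F1 | step 12 | (2S,3S)-3-[(tert-butyldimethylsilyloxy)methyl]-5-formyl-7-methoxy-2,3-dihydrobenzofuran-2-carboxylic acid | OC(=O)[C@H]1Oc2c(OC)cc(C=O)cc2[C@H]1CO[Si](C)(C)C(C)(C)C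
F2 | step 12 | 1,3-dioxoisoindolin-2-yl (2S,3S)-3-[(tert-butyldimethylsilyloxy)methyl]-5-formyl-7-methoxy-2,3-dihydrobenzofuran-2-carboxylate | O=C(ON1C(=O)c2ccccc2C1=O)[C@H]1Oc2c(OC)cc(C=O)cc2[C@H]1CO[Si](C)(C)C(C)(C)C
F3 | step 12 | bis(tert-butyldimethylsilyl) ether of 10 | COc1cc([C@H](O[Si](C)(C)C(C)(C)C)[C@@H](CO[Si](C)(C)C(C)(C)C)Oc2c(OC)cc(Br)cc2OC)ccc1O[Si](C(C)C)(C(C)C)C(C)C
F4 | step 12 | arylzinc chloride derived from F3 | COc1cc([C@H](O[Si](C)(C)C(C)(C)C)[C@@H](CO[Si](C)(C)C(C)(C)C)Oc2c(OC)cc([Zn]Cl)cc2OC)ccc1O[Si](C(C)C)(C(C)C)C(C)C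
F5 | step 12 | tris(tert-butyldimethylsilyl) triisopropylsilyl ether of 22 | COc1cc([C@H](O[Si](C)(C)C(C)(C)C)[C@@H](CO[Si](C)(C)C(C)(C)C)Oc2c(OC)cc([C@@H]3Oc4c(OC)cc(C=O)cc4[C@H]3CO[Si](C)(C)C(C)(C)C)cc2OC)ccc1O[Si](C(C)C)(C(C)C)C(C)C
F6 | step 4 | (S)-4-benzyl-3-[2-(4-bromo-2,6-dimethoxyphenoxy)acetyl]oxazolidin-2-one | O=C(COc1c(OC)cc(Br)cc1OC)N1[C@@H](Cc2ccccc2)COC1=O
F7 | step 4 | (S)-4-benzyl-3-[(2S,3R)-2-(4-bromo-2,6-dimethoxyphenoxy)-3-hydroxy-3-[3-methoxy-4-(triisopropylsilyloxy)phenyl]propanoyl]oxazolidin-2-one | COc1cc([C@@H](O)[C@@H](C(=O)N2[C@@H](Cc3ccccc3)COC2=O)Oc4c(OC)cc(Br)cc4OC)ccc1O[Si](C(C)C)(C(C)C)C(C)C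
F8 | step 4 | (1R,2R)-2-(4-bromo-2,6-dimethoxyphenoxy)-1-[3-methoxy-4-(triisopropylsilyloxy)phenyl]propane-1,3-diol (threo) | COc1cc([C@@H](O)[C@@H](CO)Oc2c(OC)cc(Br)cc2OC)ccc1O[Si](C(C)C)(C(C)C)C(C)C
F9 | step 4 | (2R,3R)-2-(4-bromo-2,6-dimethoxyphenoxy)-3-hydroxy-3-[3-methoxy-4-(triisopropylsilyloxy)phenyl]propyl acetate | COc1cc([C@@H](O)[C@@H](COC(C)=O)Oc2c(OC)cc(Br)cc2OC)ccc1O[Si](C(C)C)(C(C)C)C(C)C
F10 | step 4 | (1S,2R)-3-acetoxy-2-(4-bromo-2,6-dimethoxyphenoxy)-1-[3-methoxy-4-(triisopropylsilyloxy)phenyl]propyl 4-nitrobenzoate | COc1cc([C@H](OC(=O)c2ccc(cc2)[N+](=O)[O-])[C@@H](COC(C)=O)Oc3c(OC)cc(Br)cc3OC)ccc1O[Si](C(C)C)(C(C)C)C(C)C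
F11 | step 9 | 4-[5-(1,3-dioxolan-2-yl)-3-methoxy-2-(methoxymethoxy)phenyl]furan-2(5H)-one | O=C1OCC(c2cc(C3OCCO3)cc(OC)c2OCOC)=C1
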